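Numbering: C1=C2 terminal alkene, C10 carbinol, C11–C14 oxolane carbons (ring oxygen between C11 and C14), C15–C19 pentyl. The strategy rests on the oxolane carrying the C13 oxygen and the C14 pentyl group cis to each other and both trans to the C11 side chain.
Target ⇐ debenzylation at C10 and lauroylation of the C13 hydroxyl of the 2-pentyloxolan-3-ol.
2-Pentyloxolan-3-ol ⇐ syn addition of oxygen (C13–O) and pentyl (C14–C15) across C13=C14 of a 2-substituted 2,3-dihydrofuran: dimethyldioxirane epoxidation anti to C11, then syn opening by tripentylaluminium.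
Dihydrofuran (the only ring of the target, closed first, O–C14) ⇐ molybdenum-mediated 5-endo cycloisomerisation of the (10R,11R)-alkynol ⇐ chelation-controlled propargylation (C11–C12) of (R)-2-(benzyloxy)undec-10-enal.
Aldehyde ⇐ (R)-glycidyl trityl ether + oct-7-enylmagnesium bromide (C10 from the chiral pool); the transient oxirane of the key step is the only other ring formed.

Key step: step 8

Remark on the chemistry: 8-bromooct-1-ene and (R)-glycidyl trityl ether are taken as purchasable. Tripentylaluminium carries three pentyl groups, so step 7 consumes three molecules of 1-bromopentane for each AlCl3. It is made and used as its diethyl ether complex in solution, and its SMILES is written for the ether-free alane.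

Step 1
Reactants: 1 8-bromooct-1-ene; 2 (R)-glycidyl trityl ether [(2R)-2-(trityloxymethyl)oxirane]
Product: 4 (R)-1-(trityloxy)undec-10-en-2-ol, via oct-7-enylmagnesium bromide 3 (not isolated)
Conditions: Mg, THF, rt; then CuI (10 mol %), 2, THF, −30 → 0 °C; sat. aq NH4Cl
Reagents that add atoms: none
Why: Copper-catalysed Grignard opening of a terminal epoxide occurs at the unsubstituted carbon, so the C–O stereocenter of the glycidyl ether is carried over untouched as C10 (R).

Step 2
Reactants: 4 (R)-1-(trityloxy)undec-10-en-2-ol
Product: 5 (R)-2-(benzyloxy)-1-(trityloxy)undec-10-ene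
Conditions: NaH (1.5 equiv), BnBr (1.3 equiv), Bu4NI (cat.), THF/DMF, 0 °C → rt
Reagents that add atoms: benzyl bromide BrCc1ccccc1
Why: Williamson etherification of the secondary sodium alkoxide with benzyl bromide is reliable here because the trityl ether and the terminal alkene are inert to base and the stereocenter is not involved.

Step 3
Reactants: 5 (R)-2-(benzyloxy)-1-(trityloxy)undec-10-ene
Product: 6 (R)-2-(benzyloxy)undec-10-en-1-ol
Conditions: TsOH·H2O (0.1 equiv), MeOH/CH2Cl2 (1:1), rt
Reagents that add atoms: none
Why: Acid-catalysed methanolysis of the trityl ether proceeds through the stabilised trityl cation under conditions that leave the benzyl ether and the alkene alone.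

Step 4
Reactants: 6 (R)-2-(benzyloxy)undec-10-en-1-ol
Product: 7 (R)-2-(benzyloxy)undec-10-enal
Conditions: (COCl)2, DMSO, CH2Cl2, −78 °C; Et3N, −78 → −20 °C; used crude at once
Reagents that add atoms: none
Why: Swern oxidation at low temperature stops at the aldehyde and should not epimerise the α-alkoxy center, the product being used without chromatography.

Step 5
Reactants: 7 (R)-2-(benzyloxy)undec-10-enal; 8 allenyltributylstannane
Product: 9 (10R,11R)-10-(benzyloxy)tetradec-1-en-13-yn-11-ol
Conditions: MgBr2·OEt2 (2.5 equiv), CH2Cl2, −20 °C; then 8 (1.5 equiv), −20 → 0 °C; sat. aq NH4Cl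
Reagents that add atoms: none
Why: MgBr2 bridges the carbonyl and benzyloxy oxygens (Cram chelate) and the allenylstannane adds by SE2' propargylation to the face opposite the non-8-enyl chain, which sets C11 (R) syn to C10–OBn.

Step 6
Reactants: 9 (10R,11R)-10-(benzyloxy)tetradec-1-en-13-yn-11-ol
Product: 10 (R)-2-[(R)-1-(benzyloxy)dec-9-enyl]-2,3-dihydrofuran
Conditions: Mo(CO)6 (0.25 equiv), Et3N/Et2O, hν (350 nm), rt; then 9, rt, dark; Et3N-deactivated silica
Reagents that add atoms: none
Why: Alkynol cycloisomerisation, in which (Et3N)Mo(CO)5 converts the terminal alkyne into a molybdenum vinylidene whose electrophilic α-carbon (C14) is attacked by the C11 hydroxyl in a 5-endo sense and protodemetalation releases the 2,3-dihydrofuran without touching C10 or C11.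

Step 7
Reactants: 11 1-bromopentane (3 equiv per aluminium)
Product: 13 tripentylaluminium, via pentylmagnesium bromide 12 (not isolated)
Conditions: 11 (3.0 equiv), Mg (3.3 equiv), Et2O, reflux; then AlCl3 (1.0 equiv), Et2O, 0 °C → rt; diluted with hexane, filtered under argon, solvent exchanged for CH2Cl2
Reagents that add atoms: 1-bromopentane (second and third equivalents of 11) CCCCCBr.CCCCCBr; aluminium trichloride Cl[Al](Cl)Cl
Why: Salt metathesis (transmetallation) of three molecules of the Grignard reagent with one AlCl3 replaces all three chlorides by pentyl and gives the trialkylalane, kept as its ether complex once the magnesium halide has been filtered off.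

Step 8
Reactants: 10 (R)-2-[(R)-1-(benzyloxy)dec-9-enyl]-2,3-dihydrofuran; 13 tripentylaluminium
Product: 15 (2S,3S,5R)-5-[(R)-1-(benzyloxy)dec-9-enyl]-2-pentyltetrahydrofuran-3-ol, via dihydrofuran epoxide 14 (not isolated)
Conditions: DMDO (1.1 equiv, in acetone), CH2Cl2, −78 → −40 °C; volatiles removed at ≤ 0 °C; then 13 (3 equiv), CH2Cl2, −78 → 0 °C; aq potassium sodium tartrate
Reagents that add atoms: dimethyldioxirane CC1(C)OO1
Why: Dimethyldioxirane transfers oxygen in a concerted spiro fashion to the electron-rich C13=C14 enol ether, far faster than to the monosubstituted C1=C2 alkene, and from the ring face away from the branched C11 substituent, which fixes C13–O (S). Tripentylaluminium then coordinates the oxirane oxygen, the C14–O bond ionises with help from the ring oxygen to an oxocarbenium/alkoxyaluminate ion pair, and a pentyl group passes from aluminium to C14 within this pair on the face of the departing oxygen, which fixes C14 (S) by retention. The closest known reaction type is the syn C-glycosylation of glycal epoxides (1,2-anhydro sugars) with trialkyl- and triarylaluminium reagents. The only ring closed is the transient oxirane (concerted [2+1] oxygen transfer), which is opened again in the same operation, so no ring of the product is formed here and the oxolane is already in place. The step needs chemoselectivity for the enol ether (secured by its much higher nucleophilicity and one equivalent of oxidant at low temperature), anti facial selectivity (secured by the C11 CH(OBn)R group on the nearly flat five-membered ring), opening at C14 and not at C13 (secured by oxocarbenium stabilisation), and syn transfer of pentyl in preference to hydride or external attack (secured by internal delivery in a non-coordinating solvent at low temperature with the magnesium halide removed).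

Step 9
Reactants: 15 (2S,3S,5R)-5-[(R)-1-(benzyloxy)dec-9-enyl]-2-pentyltetrahydrofuran-3-ol; 16 dodecanoic acid
Product: 17 (2S,3S,5R)-5-[(R)-1-(benzyloxy)dec-9-enyl]-2-pentyltetrahydrofuran-3-yl dodecanoate
Conditions: DCC (1.3 equiv), DMAP (0.2 equiv), CH2Cl2, 0 °C → rt
Reagents that add atoms: none
Why: Steglich esterification acylates the only free hydroxyl (C13) with retention, DMAP carrying the acyl group to the hindered secondary alcohol.

Step 10
Reactants: 17 (2S,3S,5R)-5-[(R)-1-(benzyloxy)dec-9-enyl]-2-pentyltetrahydrofuran-3-yl dodecanoate
Product: 18 (2S,3S,5R)-5-[(R)-1-hydroxydec-9-enyl]-2-pentyltetrahydrofuran-3-yl dodecanoate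
Conditions: BCl3 (3 equiv, 1 M in CH2Cl2), pentamethylbenzene (4 equiv), CH2Cl2, −78 °C; then H2O, −78 °C → rt
Reagents that add atoms: none
Why: BCl3 cleaves the benzyl ether by Lewis acid activation at −78 °C with pentamethylbenzene trapping the benzyl cation by Friedel–Crafts alkylation, conditions under which the ester, the oxolane and the terminal alkene should persist.

Compound list
1 | 8-bromooct-1-ene | C=CCCCCCCBr | starting material
2 | (R)-glycidyl trityl ether [(2R)-2-(trityloxymethyl)oxirane] | C1[C@@H](O1)COC(c2ccccc2)(c2ccccc2)c2ccccc2 | starting material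
3 | oct-7-enylmagnesium bromide | C=CCCCCCC[Mg]Br | intermediate
4 | (R)-1-(trityloxy)undec-10-en-2-ol | C=CCCCCCCC[C@@H](O)COC(c1ccccc1)(c1ccccc1)c1ccccc1 | intermediate
5 | (R)-2-(benzyloxy)-1-(trityloxy)undec-10-ene | C=CCCCCCCC[C@@H](OCc1ccccc1)COC(c1ccccc1)(c1ccccc1)c1ccccc1 | intermediate
6 | (R)-2-(benzyloxy)undec-10-en-1-ol | C=CCCCCCCC[C@@H](OCc1ccccc1)CO | intermediate
7 | (R)-2-(benzyloxy)undec-10-enal | C=CCCCCCCC[C@@H](OCc1ccccc1)C=O | intermediate
8 | allenyltributylstannane | C=C=C[Sn](CCCC)(CCCC)CCCC | starting material
9 | (10R,11R)-10-(benzyloxy)tetradec-1-en-13-yn-11-ol | C=CCCCCCCC[C@@H](OCc1ccccc1)[C@H](O)CC#C | intermediate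
10 | (R)-2-[(R)-1-(benzyloxy)dec-9-enyl]-2,3-dihydrofuran | C=CCCCCCCC[C@@H](OCc1ccccc1)[C@H]1CC=CO1 | intermediate
11 | 1-bromopentane | CCCCCBr | starting material
12 | pentylmagnesium bromide | CCCCC[Mg]Br | intermediate
13 | tripentylaluminium | CCCCC[Al](CCCCC)CCCCC | intermediate
14 | (1R,3R,5S)-3-[(R)-1-(benzyloxy)dec-9-enyl]-2,6-dioxabicyclo[3.1.0]hexane | C=CCCCCCCC[C@@H](OCc1ccccc1)[C@H]1C[C@@H]2O[C@@H]2O1 | intermediate
15 | (2S,3S,5R)-5-[(R)-1-(benzyloxy)dec-9-enyl]-2-pentyltetrahydrofuran-3-ol | C=CCCCCCCC[C@@H](OCc1ccccc1)[C@H]1C[C@H](O)[C@H](CCCCC)O1 | intermediate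
16 | dodecanoic acid | CCCCCCCCCCCC(=O)O | starting material
17 | (2S,3S,5R)-5-[(R)-1-(benzyloxy)dec-9-enyl]-2-pentyltetrahydrofuran-3-yl dodecanoate | C=CCCCCCCC[C@@H](OCc1ccccc1)[C@H]1C[C@H](OC(=O)CCCCCCCCCCC)[C@H](CCCCC)O1 | intermediate
18 | (2S,3S,5R)-5-[(R)-1-hydroxydec-9-enyl]-2-pentyltetrahydrofuran-3-yl dodecanoate | C=CCCCCCCC[C@@H](O)[C@H]1C[C@H](OC(=O)CCCCCCCCCCC)[C@H](CCCCC)O1 | target

Total step count: 10. Longest linear sequence: 9 steps (steps 1–6 and 8–10); step 7 is a one-step reagent branch.

Steps most likely to fail

1. Step 8. The oxidant may not discriminate well enough between the two faces of the nearly planar dihydrofuran, since only the C11 substituent across the ring tells them apart. The labile epoxide may also be hydrolysed or opened by residual halide before the alane acts. A pentyl–aluminium group may hand over a β-hydrogen instead of pentyl, or deliver pentyl from the wrong face. The fallback sets out from alkynol 9 and comes back at alcohol 15, forming the O–C14 bond last with inversion instead of adding carbon to a ring. The dianion of 9 (n-BuLi, 2.1 equiv, THF/DMPU, −78 → 0 °C) would be alkylated at the alkyne terminus with 1-bromopentane 11 to give (10R,11R)-10-(benzyloxy)nonadec-1-en-13-yn-11-ol F1. Semihydrogenation over Pd/CaCO3 poisoned with Pb(OAc)2 and quinoline, stopped after one equivalent of H2, should give (10R,11R,13Z)-10-(benzyloxy)nonadeca-1,13-dien-11-ol F2. Hydroxyl-directed epoxidation with VO(acac)2 and t-BuOOH in CH2Cl2 is expected, through the chair-like vanadate transition state with the C11 substituent equatorial, to place the oxirane oxygen syn to the C11 hydroxyl and leave the remote terminal alkene alone, giving (10R,11R,13S,14R)-10-(benzyloxy)-13,14-epoxynonadec-1-en-11-ol F3. Catalytic camphorsulfonic acid in CH2Cl2 should then close the oxolane by 5-endo attack of the C11 hydroxyl at C14 with inversion, which gives the 2,3-cis-2,5-trans alcohol 15.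

2. Step 6. The photogenerated molybdenum catalyst may turn over slowly or decay, the terminal alkene may migrate if carbonyl-metal species are irradiated in its presence, and the acid-labile enol ether may hydrate on purification. The fallback sets out from alkynol 9 and comes back at dihydrofuran 10, using π-acid hydroalkoxylation followed by elimination instead of a vinylidene. Ph3PAuCl/AgBF4 (2 mol % each) with catalytic TsOH in ethanol should bring about 5-endo cyclisation and ethanol addition to give (5R)-5-[(R)-1-(benzyloxy)dec-9-enyl]-2-ethoxytetrahydrofuran F4 as a mixture at the acetal carbon. TMSOTf and iPr2NEt in CH2Cl2 should then eliminate ethanol from this mixed acetal to give 10.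

3. Step 5. Chelation control may be eroded by a competing open transition state, the stannane may isomerise to its propargyl form and give the allenyl carbinol, and the α-alkoxy aldehyde may epimerise if the addition is slow. The fallback sets out from bromide 1 through its Grignard reagent 3 and comes back at alkynol 9, taking both C10 and C11 from the chiral pool and forming C12–C13 by acetylide opening; it also replaces steps 1–4. Grignard reagent 3 with CuI (10 mol %) would open one ring of an excess of (2R,2'R)-2,2'-bioxirane (C1[C@@H](O1)[C@H]1CO1, available from D-threitol) at its terminal carbon to give (R)-1-[(R)-oxiran-2-yl]dec-9-en-1-ol F5. Benzylation under non-basic conditions (BnBr, Ag2O, CH2Cl2), chosen to avoid epoxide migration, should give (R)-2-[(R)-1-(benzyloxy)dec-9-enyl]oxirane F6. Lithium acetylide–ethylenediamine complex in DMSO at rt should then open the terminal epoxide at C12 to give 9.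

Further compounds
F1 | step 8 | (10R,11R)-10-(benzyloxy)nonadec-1-en-13-yn-11-ol | C=CCCCCCCC[C@@H](OCc1ccccc1)[C@H](O)CC#CCCCCC
F2 | step 8 | (10R,11R,13Z)-10-(benzyloxy)nonadeca-1,13-dien-11-ol | C=CCCCCCCC[C@@H](OCc1ccccc1)[C@H](O)C/C=C\CCCCC
F3 | step 8 | (10R,11R,13S,14R)-10-(benzyloxy)-13,14-epoxynonadec-1-en-11-ol | C=CCCCCCCC[C@@H](OCc1ccccc1)[C@H](O)C[C@@H]1O[C@@H]1CCCCC
F4 | step 6 | (5R)-5-[(R)-1-(benzyloxy)dec-9-enyl]-2-ethoxytetrahydrofuran | C=CCCCCCCC[C@@H](OCc1ccccc1)[C@H]1CCC(OCC)O1
F5 | step 5 | (R)-1-[(R)-oxiran-2-yl]dec-9-en-1-ol | C=CCCCCCCC[C@@H](O)[C@H]1CO1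
F6 | step 5 | (R)-2-[(R)-1-(benzyloxy)dec-9-enyl]oxirane | C=CCCCCCCC[C@@H](OCc1ccccc1)[C@H]1CO1
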